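A direct plan would build ring A from acyclic and heterocyclic pieces.
2-Bromo-3-chlorothiophene A1 would be taken in four steps (silyl blocking, halogen dance with bromination, desilylation, S-oxidation) to 2,4-dibromo-3-chlorothiophene 1,1-dioxide A2, and 2,4-dibromophenol A3 in three steps to the (Z)-aryloxy enol acetate A4.
Cycloaddition of A2 with A4 and loss of SO2 would give the cis-dienyl acetate A5; ester cleavage and alcohol oxidation would then aromatise it to the phenol.
Weak point (a): the cycloaddition that closes ring A. Its regiochemistry would rest on a small donor difference between aryloxy and acetoxy, the sulfone dimerises readily, and A5 carries two leaving groups on a diene, so loss of acetic acid or of A3 would aromatise it with one oxygen missing.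
Weak point (b): the four-step run-up to the small, labile sulfone A2, which forms no bond of the target.
Weak point (c): the hydride cleavage and reoxidation on an elimination-prone dienol, a redox detour that builds nothing.

**Retrosynthetic overview**
Ring A of the target is a catechol whose hindered oxygen on C2 (between C1–OH and C3–Br) carries ring B, so the two neighbouring C–O positions C1 and C2 are both traced back to one hypervalent iodine atom.
C1–OH comes from C1–I; the ortho-iodo diaryl ether comes from an ortho-iodonio phenolate by a 1,4 shift of ring B from iodine to the C2 oxygen.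
The zwitterion comes from 2,4-dibromo-3-chlorophenol, which has a single free ortho C–H (the future C1), and (2,4-dibromophenyl)iodine diacetate.
Both benzene rings are bought intact, so no ring is closed, no dienyl leaving group or stereocentre ever exists, and no redox correction of the skeleton is needed.

Key step: step 3

Assumption: 2-bromo-3-chlorophenol and 2,4-dibromo-1-iodobenzene are taken as catalogue compounds.

Step 1
Reactants: 1 2-bromo-3-chlorophenol
Product: 2 2,4-dibromo-3-chlorophenol
Conditions: NBS (1.0 equiv), MeCN, −10 °C → rt; chromatography
Reagents that add atoms: N-bromosuccinimide, O=C1CCC(=O)N1Br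
Why: Electrophilic aromatic bromination goes para to the hydroxyl group, the most activated free position; the only alternative is the free ortho position, and that minor isomer would be removed on silica.

Step 2
Reactants: 3 2,4-dibromo-1-iodobenzene
Product: 4 (2,4-dibromophenyl)iodine diacetate [2,4-dibromo-1-(diacetoxyiodo)benzene]
Conditions: CH3CO3H (ca. 35% in AcOH, 2.5 equiv), AcOH, 30–35 °C; precipitation with water
Reagents that add atoms: peracetic acid, CC(=O)OO; acetic acid, CC(=O)O
Why: Peracid oxidation of an aryl iodide to the (diacetoxyiodo)arene is a standard preparation of trivalent iodine reagents, and the aryl bromides are inert to it.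

Step 3
Reactants: 2 2,4-dibromo-3-chlorophenol; 4 (2,4-dibromophenyl)iodine diacetate
Product: 6 1,3-dibromo-2-chloro-4-(2,4-dibromophenoxy)-5-iodobenzene, via ortho-iodonio phenolate zwitterion 5 (not isolated)
Conditions: Cs2CO3 (1.1 equiv), MeCN, 0 °C; 4 (1.05 equiv) in portions, 0 °C → rt, dark; then 70 °C
Reagents that add atoms: none
Why: The cesium phenolate of 2 should displace acetate on the trivalent iodine of 4 and the iodine should then bond to the single free ortho carbon of 2 to give zwitterion 5, in which the phenolate oxygen attacks the ipso carbon of the 2,4-dibromophenyl ligand through a five-membered spiro transition state and expels iodine as the monovalent aryl iodide (1,4 shift of ring B from iodine to oxygen). The closest known reaction type is the formation of aryliodonium phenolates from electron-poor phenols and (diacetoxyiodo)arenes and their thermal rearrangement to 2-iodophenyl aryl ethers, which also runs on ortho-oxido diaryliodonium salts with carbonate bases. No ring is closed and no stereocentre is formed; the step makes the ether bond O–C1' and the C1–I bond of ring A in one operation, the iodine marking the carbon that becomes C1–OH. Site selectivity is secured by the substrate, since the para and the second ortho position of 2 carry bromine and only the future C1 has an ortho C–H. C-iodination rather than two-electron oxidation of the phenol is expected because 2 is comparable in acidity to 4-nitrophenol and no nucleophilic solvent is present, and only ring B can migrate because the attacking oxygen sits on ring A. Ipso attack should win over displacement of the ortho bromine of ring B because the aryliodonio group is by far the better leaving group, and the ortho and para bromines of ring B stabilise the negative charge in the transition state.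

Step 4
Reactants: 6 1,3-dibromo-2-chloro-4-(2,4-dibromophenoxy)-5-iodobenzene
Product: 9 3,5-dibromo-4-chloro-2-(2,4-dibromophenoxy)phenol, via arylmagnesium chloride 7 (not isolated), via dimethyl arylboronate 8 (not isolated)
Conditions: i-PrMgCl·LiCl (1.05 equiv), THF, −78 → −40 °C; B(OMe)3, −78 → 0 °C; then 30% H2O2, AcOH, 0 °C → rt
Reagents that add atoms: hydrogen peroxide, OO
Why: Iodine–magnesium exchange at the C–I bond, activated by the ortho aryloxy oxygen, is far faster than bromine–magnesium exchange at low temperature, the Grignard reagent 7 has no ortho halogen to eliminate, and borylation followed by peroxide oxidation (1,2-shift of aryl from boron to oxygen) turns the C–Mg bond into C–OH.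

**Compound list**
1 | 2-bromo-3-chlorophenol | Oc1cccc(Cl)c1Br | starting material
2 | 2,4-dibromo-3-chlorophenol | Oc1ccc(Br)c(Cl)c1Br | intermediate
3 | 2,4-dibromo-1-iodobenzene | Ic1ccc(Br)cc1Br | starting material
4 | (2,4-dibromophenyl)iodine diacetate [2,4-dibromo-1-(diacetoxyiodo)benzene] | CC(=O)OI(OC(C)=O)c1ccc(Br)cc1Br | intermediate
5 | 2,4-dibromo-3-chloro-6-[(2,4-dibromophenyl)iodonio]phenolate | [O-]c1c(Br)c(Cl)c(Br)cc1[I+]c1ccc(Br)cc1Br | intermediate
6 | 1,3-dibromo-2-chloro-4-(2,4-dibromophenoxy)-5-iodobenzene | Ic1cc(Br)c(Cl)c(Br)c1Oc1ccc(Br)cc1Br | intermediate
7 | [3,5-dibromo-4-chloro-2-(2,4-dibromophenoxy)phenyl]magnesium chloride | Cl[Mg]c1cc(Br)c(Cl)c(Br)c1Oc1ccc(Br)cc1Br | intermediate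
8 | dimethyl [3,5-dibromo-4-chloro-2-(2,4-dibromophenoxy)phenyl]boronate | COB(OC)c1cc(Br)c(Cl)c(Br)c1Oc1ccc(Br)cc1Br | intermediate
9 | 3,5-dibromo-4-chloro-2-(2,4-dibromophenoxy)phenol | Oc1cc(Br)c(Cl)c(Br)c1Oc1ccc(Br)cc1Br | target

Total step count: 4. Longest linear sequence: 3 steps (1 → 2 → 6 → 9); step 2 is a one-step branch.

**Steps most likely to fail**

Step 3. Two-electron oxidation of the phenolate by the iodine reagent (attack of acetate or adventitious water on a ring carbon of the O-bound aryloxyiodane, loss of 3 and of bromide, quinoid products) may outrun C-iodination, or the zwitterion may pass ring B to a second phenolate intermolecularly. The fallback makes the two bonds separately by known chemistry; it sets out from 2 and comes back to the route at 6. Compound 2 would be iodinated at its free ortho position (N-iodosuccinimide, cat. TsOH, MeCN) to 2,4-dibromo-3-chloro-6-iodophenol F1. Its sodium salt would then be O-arylated with bis(2,4-dibromophenyl)iodonium chloride F2 in aqueous NaOH/dioxane at reflux, the classical arylation used for polybrominated diphenyl ethers. F2 would come from 1,3-dibromobenzene F3 and iodyl sulfate, (IO)2SO4, made from I2 and KIO3 in H2SO4, followed by NaCl.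

Step 4. Bromine–magnesium exchange at the bromine flanked by oxygen and chlorine, or proton quench of the aryl Grignard reagent before borylation, may erode chemoselectivity. The fallback sets out from 6 and comes back at 9: copper-catalysed hydroxylation of the C–I bond (CuI, 1,10-phenanthroline, KOH, DMSO/H2O, 80 °C), in which monovalent copper inserts into the C–I bond much faster than into C–Br. No new compound is made (F0).

Step 1. Bromination at the unhindered ortho position instead of the para position flanked by chlorine, or over-bromination, may give an inseparable mixture. The fallback does not set out from 1: it replaces 1 by commercial 1,3-dibromo-2-chlorobenzene F4 and comes back to the route at 2. F4 would be deprotonated ortho to bromine with LDA in the presence of B(Oi-Pr)3 (THF, −78 °C, in situ trapping to forestall halogen migration and aryne formation). Acidic work-up would give (2,4-dibromo-3-chlorophenyl)boronic acid F5, which would be oxidised with H2O2/NaOH to 2.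

**Further compounds**
F1 | step 3 | 2,4-dibromo-3-chloro-6-iodophenol | Oc1c(Br)c(Cl)c(Br)cc1I
F2 | step 3 | bis(2,4-dibromophenyl)iodonium chloride | Brc1ccc([I+]c2ccc(Br)cc2Br)c(Br)c1.[Cl-]
F3 | step 3 | 1,3-dibromobenzene | Brc1cccc(Br)c1
F0 | step 4 | none | none
F4 | step 1 | 1,3-dibromo-2-chlorobenzene | Clc1c(Br)cccc1Br
F5 | step 1 | (2,4-dibromo-3-chlorophenyl)boronic acid | OB(O)c1ccc(Br)c(Cl)c1Br
A1 | direct plan | 2-bromo-3-chlorothiophene | Clc1ccsc1Br
A2 | direct plan | 2,4-dibromo-3-chlorothiophene 1,1-dioxide | O=S1(=O)C=C(Br)C(Cl)=C1Br
A3 | direct plan | 2,4-dibromophenol | Oc1ccc(Br)cc1Br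
A4 | direct plan | (Z)-2-(2,4-dibromophenoxy)ethenyl acetate | CC(=O)O/C=C\Oc1ccc(Br)cc1Br
A5 | direct plan | cis-3,5-dibromo-4-chloro-6-(2,4-dibromophenoxy)cyclohexa-2,4-dien-1-yl acetate (racemic) | CC(=O)O[C@@H]1C=C(Br)C(Cl)=C(Br)[C@@H]1Oc1ccc(Br)cc1Br
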